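Late in the run, at 30 h, the flask will stand where the order of its rate has taken it, and the next decision hangs on that: the flask is left as charged if target passes half of the substrate by then, and otherwise a second portion of free catalyst is planned.

- blue: substrate 0.80 M; coupling partner 1.05 equiv; free catalyst 1.2 mol%; the very flask that is asked about, followed so far
- flask: substrate 0.80 M; coupling partner 1.05 equiv; free catalyst 1.2 mol%; time 30 h

blue run (percent of the substrate charged)

| time / h | target / % |
|---|---|
| 0.833 | 1.4 |
| 2.00 | 5.0 |
| 4.00 | 9.5 |
| 6.00 | 13.3 |

(standard deviation of a reading: 0.5 percentage points)

- what was read earlier has a scatter of 0.5 percentage points, one standard deviation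

- amount of target in percent of the substrate charged, at 6.0 h, 15 h and 30 h

The readings stop at 13.3%, too early to separate one order from another. With free catalyst at 1.2 mol%, both reagents must pass through a small pool of catalyst, and if that pool is held mostly on one reagent, the rate follows one concentration and not the product of two. This reckoning, which is an assumption, takes [coupling partner] as that concentration, which makes the run pseudo-first-order. The clock constant is then the natural logarithm of the charge of coupling partner over what remains of it, divided by the time, and the reading at 6.00 h gives 0.0226 /h. Run backwards, this clock gives 9.07% at 4.00 h against 9.5% read, inside the scatter of 0.5 percentage points. Run forwards, it gives 30.2% at 15 h and 51.7% at 30 h, so this reckoning leaves the flask as charged.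

The forecast, built on “near-equimolar second-order kinetics” and shaded down, reads 13.4%, 26% and 40%, so on its numbers the second portion is planned, and here the two part.

The flask gives 13.7%, 32.1% and 56.0%.

    catalyst intermediate D → free catalyst + target (k = 7.72 /h)
    catalyst intermediate B → by-product + catalyst intermediate C (k = 5.64 /h)
    substrate + by-product ⇌ idle adduct, settled at all times (K = 0.556 /M)
    coupling partner + catalyst intermediate A → catalyst intermediate B (k = 7.84 /M/h)
    catalyst intermediate C → catalyst intermediate D (k = 429 /h)
    coupling partner + target → over-reaction product (k = 0.0118 /M/h)
    substrate + free catalyst → catalyst intermediate A (k = 58.0 /M/h)

Target in this flask passes the mark, and the same clock read from the value at 30 h gives 0.0254 /h, higher than the 0.0226 /h read at 6.00 h. Target in this flask stands at 56.0% at 30 h because of two things acting together, the early hour of the reading and the step from coupling partner and target to over-reaction product. The same run read at 300 h gives 85.7%, and the same run without that step gives 61.9% at 30 h.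

The numbers in the tables are simulated with made-up constants; the scatter is artificial.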